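**Plan**

- The depside ester bond (ring B carbonyl carbon to the C4 oxygen of ring A) is cut first; removing the benzyl and methyl protecting groups then traces both halves to one acid, 2-heptyl-4,6-dimethoxybenzoic acid.
- In that acid the C6–heptyl and C1–carboxyl bonds are cut together. What allows this: in ring A and ring B alike the heptyl-bearing C6 and the carboxyl-bearing C1 are adjacent, and C1 carries an oxygen-bearing C2 on its other side, the imprint of a carbon nucleophile and an electrophile added across a 3-alkoxybenzyne.
- Forward: bromination of 1-bromo-3,5-dimethoxybenzene gives the aryne precursor; heptyllithium generates 3,5-dimethoxybenzyne and adds to it, and carbon dioxide traps the aryllithium. Both benzene rings are bought; no ring is closed.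
- The common acid is then divided: loss of only the ortho methyl group gives the ring B acid, while full demethylation and benzylation give the ring A phenol. Mixed-anhydride esterification joins them and hydrogenolysis frees the acid.
- The target has no stereocentre; all selectivity questions are regiochemical (bromination site, direction of aryne addition, which methyl ether is cleaved, which hydroxyl is acylated).

Key step: step 3

Remark: heptyllithium is taken as a reagent to be prepared fresh and titrated, not bought.

**Route**

Step 1
Reactants: 1 1-bromo-3,5-dimethoxybenzene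
Product: 2 1,2-dibromo-3,5-dimethoxybenzene
Conditions: NBS (1.05 equiv), MeCN, 0 °C to rt, dark
Reagents that add atoms: N-bromosuccinimide, O=C1CCC(=O)N1Br
Why: Electrophilic aromatic bromination should go to C2, which is para to one methoxy group and ortho to the other, in preference to the more crowded C4 between both methoxy groups, and one equivalent of NBS limits a second bromination.

Step 2
Reactants: 3 1-bromoheptane
Product: 4 heptyllithium
Conditions: Li (2.2 equiv, 1% Na), Et2O, −15 to −10 °C, Ar; solution titrated and used at once
Reagents that add atoms: lithium metal, [Li]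
Why: Reductive lithiation of a primary alkyl bromide with lithium metal is the standard direct preparation of an alkyllithium, and the low temperature in ether should keep Wurtz coupling down.

Step 3
Reactants: 2 1,2-dibromo-3,5-dimethoxybenzene; 4 heptyllithium; 5 carbon dioxide
Product: 10 2-heptyl-4,6-dimethoxybenzoic acid, via (2-bromo-4,6-dimethoxyphenyl)lithium 6 (not isolated), via 3,5-dimethoxybenzyne 7 (not isolated), via (2-heptyl-4,6-dimethoxyphenyl)lithium 8 (not isolated), via lithium 2-heptyl-4,6-dimethoxybenzoate 9 (not isolated)
Conditions: 4 (3 equiv), THF/Et2O, −78 °C, slow addition of 2; −78 to −20 °C; CO2 (dry, excess), −78 °C to rt; 2 M HCl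
Reagents that add atoms: none
Why: Bromine–lithium exchange on 2 by 4 (expected at the bromine beside the methoxy group, although exchange at the other bromine leads to the same aryne) gives 6, which loses LiBr to form aryne 7; a second equivalent of 4 adds to give 8, CO2 carboxylates 8 to 9, and acid liberates 10. The closest known reaction type is the carbolithiation of 3-alkoxyarynes with carboxylation of the resulting ortho-alkoxy aryllithium, the established entry to 6-alkylsalicylic and 6-alkyl-2,4-dimethoxybenzoic acids. No ring is closed and no stereocentre is formed, so two skeletal bonds are the whole outcome. The step needs regiocontrol in the addition to the unsymmetrical aryne, and the methoxy group on C3 beside the triple bond should secure it by polarising the aryne so that the heptyl group enters at the distal carbon and lithium ends on the proximal carbon, where the oxygen stabilises it inductively and by coordination; the C5 methoxy group is remote and should count for little. Adding 2 slowly to an excess of 4 keeps the aryne scarce relative to the alkyllithium, which should hold back addition of 8 to 7, bromine transfer from 2 to 8 and alkylation of the hindered 8 by the 1-bromoheptane released.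

Step 4
Reactants: 10 2-heptyl-4,6-dimethoxybenzoic acid
Product: 11 2-heptyl-6-hydroxy-4-methoxybenzoic acid
Conditions: BCl3 (2.2 equiv), CH2Cl2, −78 to 0 °C; ice water
Reagents that add atoms: none
Why: BCl3 binds the carboxyl oxygen and the ortho methoxy oxygen in a six-membered chelate, so chloride should remove only that methyl group (chelation-controlled aryl methyl ether cleavage) and leave the para methoxy group, while the low temperature guards against decarboxylation.

Step 5
Reactants: 10 2-heptyl-4,6-dimethoxybenzoic acid
Product: 12 2-heptyl-4,6-dihydroxybenzoic acid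
Conditions: BBr3 (4 equiv), CH2Cl2, −78 °C to rt; ice water, cold work-up
Reagents that add atoms: none
Why: BBr3 cleaves both aryl methyl ethers (Lewis acid ether cleavage), the usual way from 6-alkyl-2,4-dimethoxybenzoic acids to the homologous orsellinic acids, and a cold work-up without heating should spare the carboxyl group.

Step 6
Reactants: 12 2-heptyl-4,6-dihydroxybenzoic acid
Product: 13 benzyl 2-heptyl-4,6-dihydroxybenzoate
Conditions: BnBr (1.05 equiv), KHCO3 (1.2 equiv), DMF, rt
Reagents that add atoms: benzyl bromide, BrCc1ccccc1
Why: The weak base KHCO3 deprotonates only the carboxylic acid, so SN2 alkylation of the carboxylate by benzyl bromide should give the benzyl ester and leave both phenols free (chemoselective carboxylate O-alkylation).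

Step 7
Reactants: 11 2-heptyl-6-hydroxy-4-methoxybenzoic acid; 13 benzyl 2-heptyl-4,6-dihydroxybenzoate
Product: 15 benzyl 2-heptyl-4-[(2-heptyl-6-hydroxy-4-methoxybenzoyl)oxy]-6-hydroxybenzoate, via 2-heptyl-6-hydroxy-4-methoxybenzoyl trifluoroacetate 14 (not isolated)
Conditions: TFAA (4 equiv), dry toluene, rt; water
Reagents that add atoms: none
Why: Trifluoroacetic anhydride turns the hindered acid 11 into the mixed anhydride 14, which should acylate the free 4-hydroxyl of 13 (mixed-anhydride esterification, the standard depside coupling), while the 2-hydroxyl of each partner is hydrogen-bonded to its neighbouring carbonyl group and hindered, and any aryl trifluoroacetate is lost on aqueous work-up.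

Step 8
Reactants: 15 benzyl 2-heptyl-4-[(2-heptyl-6-hydroxy-4-methoxybenzoyl)oxy]-6-hydroxybenzoate
Product: 16 2-heptyl-4-[(2-heptyl-6-hydroxy-4-methoxybenzoyl)oxy]-6-hydroxybenzoic acid
Conditions: H2 (1 atm), 10% Pd/C, EtOAc, rt
Reagents that add atoms: none
Why: Catalytic hydrogenolysis of the benzyl ester over palladium on carbon should free the carboxylic acid under neutral conditions that leave the depside ester, the aryl methyl ether and the phenols untouched.

**Compound list**

1 | 1-bromo-3,5-dimethoxybenzene | COc1cc(Br)cc(OC)c1 | starting material
2 | 1,2-dibromo-3,5-dimethoxybenzene | COc1cc(OC)c(Br)c(Br)c1 | intermediate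
3 | 1-bromoheptane | CCCCCCCBr | starting material
4 | heptyllithium | [Li]CCCCCCC | intermediate
5 | carbon dioxide | O=C=O | starting material
6 | (2-bromo-4,6-dimethoxyphenyl)lithium | [Li]c1c(Br)cc(OC)cc1OC | intermediate
7 | 3,5-dimethoxybenzyne (1,2-didehydro-3,5-dimethoxybenzene) | COC1=CC(OC)=CC#C1 | intermediate
8 | (2-heptyl-4,6-dimethoxyphenyl)lithium | [Li]c1c(OC)cc(OC)cc1CCCCCCC | intermediate
9 | lithium 2-heptyl-4,6-dimethoxybenzoate | CCCCCCCc1cc(OC)cc(OC)c1C(=O)[O-].[Li+] | intermediate
10 | 2-heptyl-4,6-dimethoxybenzoic acid | CCCCCCCc1cc(OC)cc(OC)c1C(=O)O | intermediate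
11 | 2-heptyl-6-hydroxy-4-methoxybenzoic acid | CCCCCCCc1cc(OC)cc(O)c1C(=O)O | intermediate
12 | 2-heptyl-4,6-dihydroxybenzoic acid | CCCCCCCc1cc(O)cc(O)c1C(=O)O | intermediate
13 | benzyl 2-heptyl-4,6-dihydroxybenzoate | CCCCCCCc1cc(O)cc(O)c1C(=O)OCc1ccccc1 | intermediate
14 | 2-heptyl-6-hydroxy-4-methoxybenzoyl trifluoroacetate (mixed anhydride) | CCCCCCCc1cc(OC)cc(O)c1C(=O)OC(=O)C(F)(F)F | intermediate
15 | benzyl 2-heptyl-4-[(2-heptyl-6-hydroxy-4-methoxybenzoyl)oxy]-6-hydroxybenzoate | CCCCCCCc1cc(OC(=O)c2c(O)cc(OC)cc2CCCCCCC)cc(O)c1C(=O)OCc1ccccc1 | intermediate
16 | 2-heptyl-4-[(2-heptyl-6-hydroxy-4-methoxybenzoyl)oxy]-6-hydroxybenzoic acid | CCCCCCCc1cc(OC(=O)c2c(O)cc(OC)cc2CCCCCCC)cc(O)c1C(=O)O | target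

**Count**

Total steps: 8. Longest linear sequence: 6 steps (steps 1, 3, 5, 6, 7, 8).

**Steps most likely to fail**

Step 3. The aryne may be consumed by the product aryllithium instead of by heptyllithium, giving biaryl oligomers. Bromine transfer from unreacted dibromide or alkylation by the liberated 1-bromoheptane may also quench the aryllithium before carboxylation. The fallback avoids the aryne and sets out from 1. Kumada–Corriu coupling of 1 with heptylmagnesium bromide F1 (from 3 and Mg turnings in THF), catalysed by NiCl2(dppp), should give 1-heptyl-3,5-dimethoxybenzene F2. Vilsmeier–Haack formylation (POCl3, DMF) should then enter para to one methoxy group and next to the heptyl chain to give 2-heptyl-4,6-dimethoxybenzaldehyde F3. Pinnick oxidation (NaClO2, NaH2PO4, 2-methyl-2-butene, t-BuOH/water) brings the sequence back to the route at 10.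

Step 7. Acylation by the doubly ortho-substituted acyl donor may be slow, so that self-acylation of the free phenol of the acid partner or acylation at the hydrogen-bonded 2-hydroxyl of the benzyl ester competes. The fallback sets out from 10, which has no free phenol. Oxalyl chloride with catalytic DMF in CH2Cl2 should give 2-heptyl-4,6-dimethoxybenzoyl chloride F4. This acylates 13 in pyridine/CH2Cl2 to benzyl 2-heptyl-4-[(2-heptyl-4,6-dimethoxybenzoyl)oxy]-6-hydroxybenzoate F5. BCl3 in CH2Cl2 (−78 to 0 °C) should then cleave the methyl ether chelated to the depside carbonyl together with the benzyl ester, which brings the sequence back at the target 16.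

Step 5. Acid-promoted loss of carbon dioxide from the electron-rich resorcylic acid may accompany the ether cleavage or the work-up. The fallback sets out from 10 and takes that loss to completion on purpose. Hot 48% HBr in AcOH should demethylate and decarboxylate 10 to 5-heptylbenzene-1,3-diol F6. Ortho-carboxylation with MeOMgOCO2Me in DMF at 120 °C (a Kolbe–Schmitt-type carboxylation through the magnesium chelate) followed by cold acid work-up returns to the route at 12.

**Further compounds**

F1 | step 3 | heptylmagnesium bromide | CCCCCCC[Mg]Br
F2 | step 3 | 1-heptyl-3,5-dimethoxybenzene | CCCCCCCc1cc(OC)cc(OC)c1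
F3 | step 3 | 2-heptyl-4,6-dimethoxybenzaldehyde | CCCCCCCc1cc(OC)cc(OC)c1C=O
F4 | step 7 | 2-heptyl-4,6-dimethoxybenzoyl chloride | CCCCCCCc1cc(OC)cc(OC)c1C(=O)Cl
F5 | step 7 | benzyl 2-heptyl-4-[(2-heptyl-4,6-dimethoxybenzoyl)oxy]-6-hydroxybenzoate | CCCCCCCc1cc(OC(=O)c2c(OC)cc(OC)cc2CCCCCCC)cc(O)c1C(=O)OCc1ccccc1
F6 | step 5 | 5-heptylbenzene-1,3-diol | CCCCCCCc1cc(O)cc(O)c1
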